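The plan rests on one disconnection: the methyl group on the quaternary carbon C1 of each ring is traced back to the methylene of a cyclopropane fused across C1 and C6. In ring A that methyl is cis to the C2 hydroxyl, so the zinc alkoxide of an (S)-cyclohex-2-en-1-ol, bearing CH2OTBS on the alkene carbon and a dioxolane at C3, delivers CH2 to its own face. One operation closes the three-membered ring, forms the C1–CH2 bond and fixes C1 relative to C2; hydrogenolysis of the C6–CH2 bond later leaves the methyl. The same alcohol, silylated at C2 and delivering from its primary hydroxyl, gives ring B. Two Z-selective Wittig reactions join the rings.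

Key step: step 6

Remarks on the chemistry
- Labels: in each ring C1 is the quaternary carbon, C2 the carbinol, C3 the ketal (later ketone, then alkylidene) carbon, C4–C6 the methylenes; C7 is the transferred methylene. TBS = tert-butyldimethylsilyl, Piv = pivaloyl.
- Assumption: in the CBS reduction the α-branched alkenyl flank of ketone 7 acts as the large group, so the (S)-catalyst gives (S)-8; if the spiroketal flank should dominate, the (R)-catalyst is taken instead.
- Design: both rings come from the single enantiomer 8. Ring B needs the methyl trans to the C2 oxygen; this is reached by silylating C2 and letting the primary hydroxyl deliver the methylene, so neither an antipodal series nor a carbinol inversion at a neopentyl centre is needed.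

Step 1
Reactants: 1 1,4-dioxaspiro[4.5]decan-6-one
Product: 3 trimethyl(1,4-dioxaspiro[4.5]dec-6-en-6-yloxy)silane, via lithium enolate 2 (not isolated)
Conditions: LiN(iPr)2, THF, −78 °C; then Me3SiCl, −78 °C to rt
Reagents that add atoms: chlorotrimethylsilane, C[Si](C)(C)Cl
Why: Enolate formation and O-silylation, regiodefined because C7 is the only enolisable α-carbon (the other is the spiro ketal carbon).

Step 2
Reactants: 3 trimethyl(1,4-dioxaspiro[4.5]dec-6-en-6-yloxy)silane
Product: 4 1,4-dioxaspiro[4.5]dec-7-en-6-one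
Conditions: Pd(OAc)2 (1.05 equiv), MeCN, rt
Reagents that add atoms: none
Why: Saegusa oxidation, in which divalent palladium is transferred to the enol ether and β-hydride elimination from the palladium enolate gives the enone and zerovalent palladium.

Step 3
Reactants: 4 1,4-dioxaspiro[4.5]dec-7-en-6-one; 5 formaldehyde
Product: 6 7-(hydroxymethyl)-1,4-dioxaspiro[4.5]dec-7-en-6-one
Conditions: 37% aq. CH2O, 4-(dimethylamino)pyridine (0.2 equiv), THF/H2O, rt
Reagents that add atoms: formaldehyde (compound 5), C=O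
Why: Morita–Baylis–Hillman reaction, in which conjugate addition of the amine gives an enolate that is hydroxymethylated at the α-carbon before the amine is expelled.

Step 4
Reactants: 6 7-(hydroxymethyl)-1,4-dioxaspiro[4.5]dec-7-en-6-one
Product: 7 7-{[(tert-butyldimethylsilyl)oxy]methyl}-1,4-dioxaspiro[4.5]dec-7-en-6-one
Conditions: tBuMe2SiCl, imidazole, CH2Cl2, 0 °C to rt
Reagents that add atoms: tert-butyldimethylsilyl chloride, CC(C)(C)[Si](C)(C)Cl
Why: Standard silylation of the primary allylic alcohol, which leaves the later carbinol as the only free hydroxyl for the key step.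

Step 5
Reactants: 7 7-{[(tert-butyldimethylsilyl)oxy]methyl}-1,4-dioxaspiro[4.5]dec-7-en-6-one
Product: 8 (6S)-7-{[(tert-butyldimethylsilyl)oxy]methyl}-1,4-dioxaspiro[4.5]dec-7-en-6-ol
Conditions: (S)-Me-CBS catalyst [(S)-1-methyl-3,3-diphenyltetrahydro-1H,3H-pyrrolo[1,2-c][1,3,2]oxazaborole, 0.2 equiv], BH3·THF, THF, −20 °C
Reagents that add atoms: none
Why: CBS reduction, in which the oxazaborolidine–borane complex should bind the carbonyl oxygen on the side away from the in-plane CH2OTBS-bearing alkenyl flank and deliver hydride in a 1,2-sense to one face, setting the (S)-carbinol.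

Step 6
Reactants: 8 (6S)-7-{[(tert-butyldimethylsilyl)oxy]methyl}-1,4-dioxaspiro[4.5]dec-7-en-6-ol; 9 diiodomethane
Product: 11 (1S,2S,6R)-1-{[(tert-butyldimethylsilyl)oxy]methyl}spiro[bicyclo[4.1.0]heptane-3,2'-[1,3]dioxolan]-2-ol, via ethylzinc alkoxide 10 (not isolated)
Conditions: Et2Zn (3 equiv), CH2I2 (6 equiv), CH2Cl2, −10 °C to rt; aq. NH4Cl
Reagents that add atoms: diiodomethane (compound 9), ICI
Why: Et2Zn converts the C2 hydroxyl into the ethylzinc alkoxide 10, which binds the iodomethylzinc carbenoid formed from Et2Zn and CH2I2 and passes CH2 to the C1=C6 alkene through a concerted butterfly-shaped transition state. The closest known reaction type is the hydroxyl-directed Simmons–Smith cyclopropanation of cyclic allylic alcohols, for which trisubstituted electron-rich alkenes are the best substrates. The three-membered ring closes by a [2+1] methylene transfer in which the C1–C7 and C6–C7 bonds form suprafacially on the face that carries the oxygen. The new stereocentres C1 and C6 are therefore controlled by the C2 carbinol set in step 5, and the cyclopropane is cis to the hydroxyl. The step needs facial selectivity only, and the intramolecular delivery from the pseudoaxial zinc alkoxide secures it, since the CH2OTBS group lies in the alkene plane and has no facial bias. There is a single alkene, and the ketal and silyl ether are inert to the carbenoid.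

Step 7
Reactants: 11 (1S,2S,6R)-1-{[(tert-butyldimethylsilyl)oxy]methyl}spiro[bicyclo[4.1.0]heptane-3,2'-[1,3]dioxolan]-2-ol
Product: 12 (6S,7S)-7-{[(tert-butyldimethylsilyl)oxy]methyl}-7-methyl-1,4-dioxaspiro[4.5]decan-6-ol
Conditions: H2 (3 atm), PtO2, AcOH, NaOAc, rt
Reagents that add atoms: none
Why: Catalytic hydrogenolysis of the cyclopropane on platinum should cleave the least hindered C6–C7 bond (CH to CH2), so C7 stays on the quaternary carbon as a methyl cis to the hydroxyl and no stereocentre is touched.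

Step 8
Reactants: 12 (6S,7S)-7-{[(tert-butyldimethylsilyl)oxy]methyl}-7-methyl-1,4-dioxaspiro[4.5]decan-6-ol
Product: 13 (6S,7S)-6-(TBSO)-7-(TBSOCH2)-7-methyl-1,4-dioxaspiro[4.5]decane
Conditions: tBuMe2SiOTf, 2,6-lutidine, CH2Cl2, 0 °C to rt
Reagents that add atoms: tert-butyldimethylsilyl trifluoromethanesulfonate, CC(C)(C)[Si](C)(C)OS(=O)(=O)C(F)(F)F
Why: Silylation with a silyl triflate and a hindered base caps the hindered secondary carbinol before the ketone is unveiled, which prevents α-ketol isomerisation later.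

Step 9
Reactants: 13 (6S,7S)-6-(TBSO)-7-(TBSOCH2)-7-methyl-1,4-dioxaspiro[4.5]decane
Product: 14 (2S,3S)-2-(TBSO)-3-(hydroxymethyl)-3-methylcyclohexan-1-one
Conditions: TsOH·H2O (0.3 equiv), acetone/H2O (5:1), 40 °C
Reagents that add atoms: water, O
Why: Acid-catalysed hydrolysis should remove the dioxolane and the primary silyl ether in one operation, while the secondary silyl ether wedged between the quaternary carbon and the carbonyl hydrolyses far more slowly.

Step 10
Reactants: 14 (2S,3S)-2-(TBSO)-3-(hydroxymethyl)-3-methylcyclohexan-1-one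
Product: 15 [(1S,2S)-2-(TBSO)-1-methyl-3-oxocyclohexyl]methyl pivalate (ring A ketone)
Conditions: tBuCOCl, pyridine, 4-(dimethylamino)pyridine (cat.), CH2Cl2, 0 °C to rt
Reagents that add atoms: pivaloyl chloride, CC(C)(C)C(Cl)=O
Why: Acylation of the primary alcohol gives a pivalate that is inert to ylides and can later be removed by hydride without touching silyl ethers.

Step 11
Reactants: 8 (6S)-7-{[(tert-butyldimethylsilyl)oxy]methyl}-1,4-dioxaspiro[4.5]dec-7-en-6-ol
Product: 16 (6S)-6-(TBSO)-7-(TBSOCH2)-1,4-dioxaspiro[4.5]dec-7-ene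
Conditions: tBuMe2SiOTf, 2,6-lutidine, CH2Cl2, −78 to 0 °C
Reagents that add atoms: tert-butyldimethylsilyl trifluoromethanesulfonate, CC(C)(C)[Si](C)(C)OS(=O)(=O)C(F)(F)F
Why: Silylation of the secondary allylic alcohol turns the C2 oxygen from a directing group into a bulky shielding group for the ring B series.

Step 12
Reactants: 16 (6S)-6-(TBSO)-7-(TBSOCH2)-1,4-dioxaspiro[4.5]dec-7-ene
Product: 17 [(6S)-6-(TBSO)-1,4-dioxaspiro[4.5]dec-7-en-7-yl]methanol
Conditions: HF·pyridine, pyridine, THF, 0 °C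
Reagents that add atoms: none
Why: Selective desilylation, since buffered fluoride cleaves the primary allylic silyl ether much faster than the secondary one flanked by the ketal and the substituted alkene carbon.

Step 13
Reactants: 17 [(6S)-6-(TBSO)-1,4-dioxaspiro[4.5]dec-7-en-7-yl]methanol; 9 diiodomethane
Product: 19 [(1R,2S,6S)-2-(TBSO)spiro[bicyclo[4.1.0]heptane-3,2'-[1,3]dioxolan]-1-yl]methanol, via ethylzinc alkoxide 18 (not isolated)
Conditions: Et2Zn (3 equiv), CH2I2 (6 equiv), CH2Cl2, −10 °C to rt; aq. NH4Cl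
Reagents that add atoms: diiodomethane (compound 9), ICI
Why: Simmons–Smith cyclopropanation delivered from the zinc alkoxide of the primary allylic alcohol, which can reach either face, so the face is chosen by the C2 silyl ether (pseudoaxial to avoid allylic strain with the CH2O group) and the methylene should add trans to it, setting C1 and C6.

Step 14
Reactants: 19 [(1R,2S,6S)-2-(TBSO)spiro[bicyclo[4.1.0]heptane-3,2'-[1,3]dioxolan]-1-yl]methanol
Product: 20 [(6S,7R)-6-(TBSO)-7-methyl-1,4-dioxaspiro[4.5]decan-7-yl]methanol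
Conditions: H2 (3 atm), PtO2, AcOH, NaOAc, rt
Reagents that add atoms: none
Why: Hydrogenolysis of the least hindered C6–C7 cyclopropane bond, as in step 7, leaves the methyl on C1 trans to the C2 oxygen, which is the relative configuration of ring B.

Step 15
Reactants: 20 [(6S,7R)-6-(TBSO)-7-methyl-1,4-dioxaspiro[4.5]decan-7-yl]methanol
Product: 21 [(6S,7R)-6-(TBSO)-7-methyl-1,4-dioxaspiro[4.5]decan-7-yl]methyl pivalate
Conditions: tBuCOCl, pyridine, 4-(dimethylamino)pyridine (cat.), CH2Cl2, 0 °C to rt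
Reagents that add atoms: pivaloyl chloride, CC(C)(C)C(Cl)=O
Why: Acylation of the primary alcohol under non-alkoxide conditions, which avoids silyl migration from the neighbouring oxygen.

Step 16
Reactants: 21 [(6S,7R)-6-(TBSO)-7-methyl-1,4-dioxaspiro[4.5]decan-7-yl]methyl pivalate
Product: 22 [(1R,2S)-2-(TBSO)-1-methyl-3-oxocyclohexyl]methyl pivalate (ring B ketone)
Conditions: TsOH·H2O (0.2 equiv), acetone/H2O (5:1), 40 °C
Reagents that add atoms: water, O
Why: Acid-catalysed ketal hydrolysis unveils the ketone, and the pivalate and the hindered secondary silyl ether should survive these conditions.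

Step 17
Reactants: 23 (4-bromobutoxy)(tert-butyl)dimethylsilane
Product: 24 {4-[(tert-butyldimethylsilyl)oxy]butyl}triphenylphosphonium bromide
Conditions: PPh3, MeCN, reflux
Reagents that add atoms: triphenylphosphine, c1ccc(cc1)P(c1ccccc1)c1ccccc1
Why: SN2 quaternisation of triphenylphosphine by the primary bromide gives the phosphonium salt.

Step 18
Reactants: 15 [(1S,2S)-2-(TBSO)-1-methyl-3-oxocyclohexyl]methyl pivalate; 24 {4-[(tert-butyldimethylsilyl)oxy]butyl}triphenylphosphonium bromide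
Product: 26 [(1S,2R,3Z)-2-(TBSO)-3-{4-[(tert-butyldimethylsilyl)oxy]butylidene}-1-methylcyclohexyl]methyl pivalate, via phosphorus ylide 25 (not isolated)
Conditions: 24 (2.5 equiv), KN(SiMe3)2 (2.4 equiv), THF, 0 °C; then 15, −78 °C to rt
Reagents that add atoms: none
Why: Wittig olefination under salt-free conditions, relying on the known tendency of non-stabilised ylides to react with α-oxygenated ketones under kinetic control so that the alkyl chain ends up cis to the oxygen-bearing carbon, here the Z alkene.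

Step 19
Reactants: 26 [(1S,2R,3Z)-2-(TBSO)-3-{4-[(tert-butyldimethylsilyl)oxy]butylidene}-1-methylcyclohexyl]methyl pivalate
Product: 27 [(1S,2R,3Z)-2-(TBSO)-3-(4-hydroxybutylidene)-1-methylcyclohexyl]methyl pivalate
Conditions: HF·pyridine, pyridine, THF, 0 °C
Reagents that add atoms: none
Why: Selective desilylation of the unhindered primary silyl ether in the presence of the hindered secondary allylic one.

Step 20
Reactants: 27 [(1S,2R,3Z)-2-(TBSO)-3-(4-hydroxybutylidene)-1-methylcyclohexyl]methyl pivalate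
Product: 28 [(1S,2R,3Z)-2-(TBSO)-3-(4-iodobutylidene)-1-methylcyclohexyl]methyl pivalate
Conditions: I2, PPh3, imidazole, CH2Cl2, 0 °C to rt
Reagents that add atoms: iodine, II
Why: Appel-type iodination, in which the alkoxyphosphonium ion of the primary alcohol is displaced by iodide under neutral conditions.

Step 21
Reactants: 28 [(1S,2R,3Z)-2-(TBSO)-3-(4-iodobutylidene)-1-methylcyclohexyl]methyl pivalate
Product: 29 {(4Z)-4-[(2R,3S)-2-(TBSO)-3-methyl-3-(pivaloyloxymethyl)cyclohexylidene]butyl}triphenylphosphonium iodide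
Conditions: PPh3, MeCN, 80 °C
Reagents that add atoms: triphenylphosphine, c1ccc(cc1)P(c1ccccc1)c1ccccc1
Why: SN2 quaternisation of triphenylphosphine by the primary iodide under neutral conditions that leave the ester and silyl ether intact.

Step 22
Reactants: 29 {(4Z)-4-[(2R,3S)-2-(TBSO)-3-methyl-3-(pivaloyloxymethyl)cyclohexylidene]butyl}triphenylphosphonium iodide; 22 [(1R,2S)-2-(TBSO)-1-methyl-3-oxocyclohexyl]methyl pivalate
Product: 31 bis-pivalate of the Z,Z-diene, [(1S,2R,3Z)-2-(TBSO)-3-{(4Z)-4-[(2R,3R)-2-(TBSO)-3-methyl-3-(pivaloyloxymethyl)cyclohexylidene]butylidene}-1-methylcyclohexyl]methyl pivalate, via phosphorus ylide 30 (not isolated)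
Conditions: KN(SiMe3)2 (1.0 equiv), THF, −78 to 0 °C; then 22 (1.3 equiv), −78 °C to rt
Reagents that add atoms: none
Why: Second Wittig olefination of an α-silyloxy ketone with a non-stabilised ylide, expected for the same kinetic reason as in step 18 to place the chain cis to C2' and so to give the second Z alkene.

Step 23
Reactants: 31 bis-pivalate of the Z,Z-diene
Product: 32 diol, [(1S,2R,3Z)-2-(TBSO)-3-{(4Z)-4-[(2R,3R)-2-(TBSO)-3-(hydroxymethyl)-3-methylcyclohexylidene]butylidene}-1-methylcyclohexyl]methanol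
Conditions: iBu2AlH (6 equiv), CH2Cl2, −78 °C; aq. Rochelle salt
Reagents that add atoms: none
Why: Hydride reduction cleaves both pivalate esters to the primary alcohols, while silyl ethers and alkenes are inert.

Step 24
Reactants: 32 diol
Product: 33 dialdehyde, (1R,2R,3Z)-2-(TBSO)-3-{(4Z)-4-[(2R,3S)-2-(TBSO)-3-formyl-3-methylcyclohexylidene]butylidene}-1-methylcyclohexane-1-carbaldehyde
Conditions: Dess–Martin periodinane, pyridine, CH2Cl2, 0 °C to rt
Reagents that add atoms: none
Why: Dess–Martin oxidation of the neopentyl primary alcohols gives aldehydes on quaternary carbons, which cannot epimerise.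

Step 25
Reactants: 33 dialdehyde; 34 allylmagnesium bromide
Product: 35 bis(homoallylic alcohol), 33 with each CHO converted into CH(OH)CH2CH=CH2 (both new carbinol centres uncontrolled)
Conditions: CH2=CHCH2MgBr (excess), Et2O/THF, −78 °C; aq. NH4Cl
Reagents that add atoms: allylmagnesium bromide (compound 34), C=CC[Mg]Br
Why: Grignard addition of the symmetrical allyl nucleophile to both non-enolisable aldehydes avoids the α/γ regiochemistry problem of a prenyl metal, and the new carbinol centres are removed in step 27.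

Step 26
Reactants: 35 bis(homoallylic alcohol); 36 2-methyl-2-butene
Product: 37 bis(prenyl carbinol), 35 with each CH2CH=CH2 converted into CH2CH=C(CH3)2
Conditions: second-generation Grubbs catalyst RuCl2(=CHPh)(PCy3)(H2IMes) (5 mol%), 2-methyl-2-butene/CH2Cl2, 35 °C
Reagents that add atoms: 2-methyl-2-butene (compound 36), CC=C(C)C
Why: Olefin cross-metathesis with 2-methyl-2-butene converts each terminal vinyl group into the isopropylidene terminus, while the trisubstituted exocyclic alkenes are too hindered to enter the catalytic cycle.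

Step 27
Reactants: 37 bis(prenyl carbinol)
Product: 38 bis-silyl ether of the target, 1-[(1R,2R,3Z)-2-(TBSO)-3-{(4Z)-4-[(2R,3S)-2-(TBSO)-3-methyl-3-(4-methylpent-3-enoyl)cyclohexylidene]butylidene}-1-methylcyclohexyl]-4-methylpent-3-en-1-one
Conditions: Dess–Martin periodinane, pyridine, CH2Cl2, 0 °C to rt
Reagents that add atoms: none
Why: Buffered Dess–Martin oxidation of the homoallylic alcohols gives the β,γ-unsaturated ketones under conditions that should not move the alkene into conjugation.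

Step 28
Reactants: 38 bis-silyl ether of the target
Product: 39 CNP0297042.3, 1-[(1R,2R,3Z)-2-hydroxy-3-{(4Z)-4-[(2R,3S)-2-hydroxy-3-methyl-3-(4-methylpent-3-enoyl)cyclohexylidene]butylidene}-1-methylcyclohexyl]-4-methylpent-3-en-1-one
Conditions: HF·pyridine, THF, 0 °C to rt
Reagents that add atoms: none
Why: Desilylation with mildly acidic fluoride frees both carbinols without the base that would trigger retro-aldol cleavage of the β-hydroxy ketones or conjugation of the β,γ-enones.

Compound list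
1 | 1,4-dioxaspiro[4.5]decan-6-one | O=C1CCCCC12OCCO2 | starting material
2 | lithium 1,4-dioxaspiro[4.5]dec-6-en-6-olate | [Li]OC1=CCCCC12OCCO2 | intermediate
3 | trimethyl(1,4-dioxaspiro[4.5]dec-6-en-6-yloxy)silane | C[Si](C)(C)OC1=CCCCC12OCCO2 | intermediate
4 | 1,4-dioxaspiro[4.5]dec-7-en-6-one | O=C1C=CCCC12OCCO2 | intermediate
5 | formaldehyde | C=O | starting material
6 | 7-(hydroxymethyl)-1,4-dioxaspiro[4.5]dec-7-en-6-one | O=C1C(CO)=CCCC12OCCO2 | intermediate
7 | 7-{[(tert-butyldimethylsilyl)oxy]methyl}-1,4-dioxaspiro[4.5]dec-7-en-6-one | CC(C)(C)[Si](C)(C)OCC1=CCCC2(OCCO2)C1=O | intermediate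
8 | (6S)-7-{[(tert-butyldimethylsilyl)oxy]methyl}-1,4-dioxaspiro[4.5]dec-7-en-6-ol | CC(C)(C)[Si](C)(C)OCC1=CCCC2(OCCO2)[C@H]1O | intermediate
9 | diiodomethane | ICI | starting material
10 | ethylzinc alkoxide of 8 | CC(C)(C)[Si](C)(C)OCC1=CCCC2(OCCO2)[C@H]1O[Zn]CC | intermediate
11 | (1S,2S,6R)-1-{[(tert-butyldimethylsilyl)oxy]methyl}spiro[bicyclo[4.1.0]heptane-3,2'-[1,3]dioxolan]-2-ol (cyclopropane cis to OH) | CC(C)(C)[Si](C)(C)OC[C@]12C[C@H]1CCC3(OCCO3)[C@H]2O | intermediate
12 | (6S,7S)-7-{[(tert-butyldimethylsilyl)oxy]methyl}-7-methyl-1,4-dioxaspiro[4.5]decan-6-ol (methyl cis to OH) | CC(C)(C)[Si](C)(C)OC[C@]1(C)CCCC2(OCCO2)[C@H]1O | intermediate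
13 | (6S,7S)-6-(TBSO)-7-(TBSOCH2)-7-methyl-1,4-dioxaspiro[4.5]decane | CC(C)(C)[Si](C)(C)OC[C@]1(C)CCCC2(OCCO2)[C@H]1O[Si](C)(C)C(C)(C)C | intermediate
14 | (2S,3S)-2-(TBSO)-3-(hydroxymethyl)-3-methylcyclohexan-1-one | OC[C@]1(C)CCCC(=O)[C@H]1O[Si](C)(C)C(C)(C)C | intermediate
15 | [(1S,2S)-2-(TBSO)-1-methyl-3-oxocyclohexyl]methyl pivalate (ring A ketone) | CC(C)(C)C(=O)OC[C@]1(C)CCCC(=O)[C@H]1O[Si](C)(C)C(C)(C)C | intermediate
16 | (6S)-6-(TBSO)-7-(TBSOCH2)-1,4-dioxaspiro[4.5]dec-7-ene | CC(C)(C)[Si](C)(C)OCC1=CCCC2(OCCO2)[C@H]1O[Si](C)(C)C(C)(C)C | intermediate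
17 | [(6S)-6-(TBSO)-1,4-dioxaspiro[4.5]dec-7-en-7-yl]methanol | OCC1=CCCC2(OCCO2)[C@H]1O[Si](C)(C)C(C)(C)C | intermediate
18 | ethylzinc alkoxide of 17 | CC[Zn]OCC1=CCCC2(OCCO2)[C@H]1O[Si](C)(C)C(C)(C)C | intermediate
19 | [(1R,2S,6S)-2-(TBSO)spiro[bicyclo[4.1.0]heptane-3,2'-[1,3]dioxolan]-1-yl]methanol (cyclopropane trans to OTBS) | OC[C@@]12C[C@@H]1CCC3(OCCO3)[C@H]2O[Si](C)(C)C(C)(C)C | intermediate
20 | [(6S,7R)-6-(TBSO)-7-methyl-1,4-dioxaspiro[4.5]decan-7-yl]methanol (methyl trans to OTBS) | OC[C@@]1(C)CCCC2(OCCO2)[C@H]1O[Si](C)(C)C(C)(C)C | intermediate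
21 | [(6S,7R)-6-(TBSO)-7-methyl-1,4-dioxaspiro[4.5]decan-7-yl]methyl pivalate | CC(C)(C)C(=O)OC[C@@]1(C)CCCC2(OCCO2)[C@H]1O[Si](C)(C)C(C)(C)C | intermediate
22 | [(1R,2S)-2-(TBSO)-1-methyl-3-oxocyclohexyl]methyl pivalate (ring B ketone) | CC(C)(C)C(=O)OC[C@@]1(C)CCCC(=O)[C@H]1O[Si](C)(C)C(C)(C)C | intermediate
23 | (4-bromobutoxy)(tert-butyl)dimethylsilane | CC(C)(C)[Si](C)(C)OCCCCBr | starting material
24 | {4-[(tert-butyldimethylsilyl)oxy]butyl}triphenylphosphonium bromide | CC(C)(C)[Si](C)(C)OCCCC[P+](c1ccccc1)(c1ccccc1)c1ccccc1.[Br-] | intermediate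
25 | {4-[(tert-butyldimethylsilyl)oxy]butylidene}triphenylphosphorane | CC(C)(C)[Si](C)(C)OCCCC=P(c1ccccc1)(c1ccccc1)c1ccccc1 | intermediate
26 | [(1S,2R,3Z)-2-(TBSO)-3-{4-[(tert-butyldimethylsilyl)oxy]butylidene}-1-methylcyclohexyl]methyl pivalate | CC(C)(C)C(=O)OC[C@]1(C)CCC/C(=C/CCCO[Si](C)(C)C(C)(C)C)[C@H]1O[Si](C)(C)C(C)(C)C | intermediate
27 | [(1S,2R,3Z)-2-(TBSO)-3-(4-hydroxybutylidene)-1-methylcyclohexyl]methyl pivalate | CC(C)(C)C(=O)OC[C@]1(C)CCC/C(=C/CCCO)[C@H]1O[Si](C)(C)C(C)(C)C | intermediate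
28 | [(1S,2R,3Z)-2-(TBSO)-3-(4-iodobutylidene)-1-methylcyclohexyl]methyl pivalate | CC(C)(C)C(=O)OC[C@]1(C)CCC/C(=C/CCCI)[C@H]1O[Si](C)(C)C(C)(C)C | intermediate
29 | {(4Z)-4-[(2R,3S)-2-(TBSO)-3-methyl-3-(pivaloyloxymethyl)cyclohexylidene]butyl}triphenylphosphonium iodide | CC(C)(C)C(=O)OC[C@]1(C)CCC/C(=C/CCC[P+](c2ccccc2)(c2ccccc2)c2ccccc2)[C@H]1O[Si](C)(C)C(C)(C)C.[I-] | intermediate
30 | ylide of 29, {(4Z)-4-[(2R,3S)-2-(TBSO)-3-methyl-3-(pivaloyloxymethyl)cyclohexylidene]butylidene}triphenylphosphorane | CC(C)(C)C(=O)OC[C@]1(C)CCC/C(=C/CCC=P(c2ccccc2)(c2ccccc2)c2ccccc2)[C@H]1O[Si](C)(C)C(C)(C)C | intermediate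
31 | [(1S,2R,3Z)-2-(TBSO)-3-{(4Z)-4-[(2R,3R)-2-(TBSO)-3-methyl-3-(pivaloyloxymethyl)cyclohexylidene]butylidene}-1-methylcyclohexyl]methyl pivalate | CC(C)(C)C(=O)OC[C@]1(C)CCC/C(=C/CC/C=C2/CCC[C@](C)(COC(=O)C(C)(C)C)[C@@H]2O[Si](C)(C)C(C)(C)C)[C@H]1O[Si](C)(C)C(C)(C)C | intermediate
32 | [(1S,2R,3Z)-2-(TBSO)-3-{(4Z)-4-[(2R,3R)-2-(TBSO)-3-(hydroxymethyl)-3-methylcyclohexylidene]butylidene}-1-methylcyclohexyl]methanol | OC[C@]1(C)CCC/C(=C/CC/C=C2/CCC[C@](C)(CO)[C@@H]2O[Si](C)(C)C(C)(C)C)[C@H]1O[Si](C)(C)C(C)(C)C | intermediate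
33 | (1R,2R,3Z)-2-(TBSO)-3-{(4Z)-4-[(2R,3S)-2-(TBSO)-3-formyl-3-methylcyclohexylidene]butylidene}-1-methylcyclohexane-1-carbaldehyde | O=C[C@]1(C)CCC/C(=C/CC/C=C2/CCC[C@](C)(C=O)[C@@H]2O[Si](C)(C)C(C)(C)C)[C@H]1O[Si](C)(C)C(C)(C)C | intermediate
34 | allylmagnesium bromide | C=CC[Mg]Br | starting material
35 | 1-[(1S,2R,3Z)-2-(TBSO)-3-{(4Z)-4-[(2R,3R)-2-(TBSO)-3-(1-hydroxybut-3-enyl)-3-methylcyclohexylidene]butylidene}-1-methylcyclohexyl]but-3-en-1-ol (side-chain carbinols as epimer mixture) | C=CCC(O)[C@]1(C)CCC/C(=C/CC/C=C2/CCC[C@](C)(C(O)CC=C)[C@@H]2O[Si](C)(C)C(C)(C)C)[C@H]1O[Si](C)(C)C(C)(C)C | intermediate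
36 | 2-methyl-2-butene | CC=C(C)C | starting material
37 | 1-[(1S,2R,3Z)-2-(TBSO)-3-{(4Z)-4-[(2R,3R)-2-(TBSO)-3-(1-hydroxy-4-methylpent-3-enyl)-3-methylcyclohexylidene]butylidene}-1-methylcyclohexyl]-4-methylpent-3-en-1-ol (side-chain carbinols as epimer mixture) | CC(C)=CCC(O)[C@]1(C)CCC/C(=C/CC/C=C2/CCC[C@](C)(C(O)CC=C(C)C)[C@@H]2O[Si](C)(C)C(C)(C)C)[C@H]1O[Si](C)(C)C(C)(C)C | intermediate
38 | 1-[(1R,2R,3Z)-2-(TBSO)-3-{(4Z)-4-[(2R,3S)-2-(TBSO)-3-methyl-3-(4-methylpent-3-enoyl)cyclohexylidene]butylidene}-1-methylcyclohexyl]-4-methylpent-3-en-1-one | CC(C)=CCC(=O)[C@]1(C)CCC/C(=C/CC/C=C2/CCC[C@](C)(C(=O)CC=C(C)C)[C@@H]2O[Si](C)(C)C(C)(C)C)[C@H]1O[Si](C)(C)C(C)(C)C | intermediate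
39 | CNP0297042.3, 1-[(1R,2R,3Z)-2-hydroxy-3-{(4Z)-4-[(2R,3S)-2-hydroxy-3-methyl-3-(4-methylpent-3-enoyl)cyclohexylidene]butylidene}-1-methylcyclohexyl]-4-methylpent-3-en-1-one | CC(C)=CCC(=O)[C@]1(C)CCC/C(=C/CC/C=C2/CCC[C@](C)(C(=O)CC=C(C)C)[C@@H]2O)[C@H]1O | target

Total step count: 28. Longest linear sequence: 21 steps (steps 1–10, then 18–28); the ring B branch (steps 11–16) and the linker salt (step 17) join it at steps 22 and 18.

Steps most likely to fail

1. Step 18 (step 22 is the same reaction type). The basic ylide may enolise the hindered ketone instead of adding to it, and kinetic control may not favour the Z alkene strongly enough on a ring ketone. The fallback is a stereospecific Horner–Wittig sequence that sets out from 15 and 23. Bromide 23 is alkylated onto Ph2P(O)H with KN(SiMe3)2 in THF to give {4-[(tert-butyldimethylsilyl)oxy]butyl}diphenylphosphine oxide F8. Its lithio derivative (n-BuLi, THF, −78 °C) is added to 15, the mixture is quenched cold and the adducts are separated by chromatography. The β-hydroxy phosphine oxide F9, meaning the adducts in which hydroxyl and phosphoryl can eclipse with the chain on the C2 side, undergoes syn-elimination with NaH in DMF. This can give only the Z alkene and comes back to the route at 26.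

2. Step 5. Both flanks of ketone 7 are bulky, so the catalyst may discriminate the carbonyl faces poorly, and the enantiomeric purity of 8, on which both rings depend, could be too low. The fallback replaces asymmetric catalysis by resolution and sets out from 7. Luche reduction (NaBH4, CeCl3·7H2O, MeOH) gives the racemic alcohol F1. Esterification with (S)-2-methoxy-2-phenylacetic acid (N,N'-dicyclohexylcarbodiimide, 4-(dimethylamino)pyridine, CH2Cl2) gives two diastereomers separable by chromatography, the (6S) ester F2 and the (6R) ester F3. Saponification of F2 (LiOH, THF/MeOH/H2O) comes back to the route at 8.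

3. Step 13. The silyl ether oxygen may bind zinc and draw the methylene to its own face, or the facial bias may be incomplete, which would erode the trans relationship needed for ring B. The fallback uses steric approach control by a free carbene on the fully silylated alkene and sets out from 16. Dibromocarbene (CHBr3, KOtBu, pentane, 0 °C) should add to the face away from the pseudoaxial silyl ether to give the dibromocyclopropane F4. Radical reduction (Bu3SnH, azobisisobutyronitrile, toluene, 80 °C) removes both bromines to give the cyclopropane F5. Hydrogenolysis as in step 14 gives the bis-silyl ether F6, and acid hydrolysis as in step 9 gives the hydroxy ketone F7. Pivaloylation as in step 10 comes back to the route at 22.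

Further compounds
F1 | step 5 | racemic 7-{[(tert-butyldimethylsilyl)oxy]methyl}-1,4-dioxaspiro[4.5]dec-7-en-6-ol | CC(C)(C)[Si](C)(C)OCC1=CCCC2(OCCO2)C1O
F2 | step 5 | (6S)-7-{[(tert-butyldimethylsilyl)oxy]methyl}-1,4-dioxaspiro[4.5]dec-7-en-6-yl (S)-2-methoxy-2-phenylacetate | CC(C)(C)[Si](C)(C)OCC1=CCCC2(OCCO2)[C@H]1OC(=O)[C@@H](OC)c1ccccc1
F3 | step 5 | (6R)-7-{[(tert-butyldimethylsilyl)oxy]methyl}-1,4-dioxaspiro[4.5]dec-7-en-6-yl (S)-2-methoxy-2-phenylacetate (separated, not used) | CC(C)(C)[Si](C)(C)OCC1=CCCC2(OCCO2)[C@@H]1OC(=O)[C@@H](OC)c1ccccc1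
F4 | step 13 | (1S,2S,6R)-7,7-dibromo-2-(TBSO)-1-(TBSOCH2)spiro[bicyclo[4.1.0]heptane-3,2'-[1,3]dioxolane] (CBr2 trans to OTBS) | CC(C)(C)[Si](C)(C)OC[C@@]12C(Br)(Br)[C@@H]1CCC3(OCCO3)[C@H]2O[Si](C)(C)C(C)(C)C
F5 | step 13 | (1R,2S,6S)-2-(TBSO)-1-(TBSOCH2)spiro[bicyclo[4.1.0]heptane-3,2'-[1,3]dioxolane] | CC(C)(C)[Si](C)(C)OC[C@@]12C[C@@H]1CCC3(OCCO3)[C@H]2O[Si](C)(C)C(C)(C)C
F6 | step 13 | (6S,7R)-6-(TBSO)-7-(TBSOCH2)-7-methyl-1,4-dioxaspiro[4.5]decane | CC(C)(C)[Si](C)(C)OC[C@@]1(C)CCCC2(OCCO2)[C@H]1O[Si](C)(C)C(C)(C)C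
F7 | step 13 | (2S,3R)-2-(TBSO)-3-(hydroxymethyl)-3-methylcyclohexan-1-one | OC[C@@]1(C)CCCC(=O)[C@H]1O[Si](C)(C)C(C)(C)C
F8 | step 18 | {4-[(tert-butyldimethylsilyl)oxy]butyl}diphenylphosphine oxide | CC(C)(C)[Si](C)(C)OCCCCP(=O)(c1ccccc1)c1ccccc1
F9 | step 18 | [(1S,2S)-2-(TBSO)-3-hydroxy-3-{4-[(tert-butyldimethylsilyl)oxy]-1-(diphenylphosphoryl)butyl}-1-methylcyclohexyl]methyl pivalate, Z-forming adduct (shown for attack on the C3 face opposite to the C2 silyl ether) | CC(C)(C)C(=O)OC[C@]1(C)CCC[C@](O)([C@@H](P(=O)(c2ccccc2)c2ccccc2)CCCO[Si](C)(C)C(C)(C)C)[C@H]1O[Si](C)(C)C(C)(C)C
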